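**Retrosynthetic overview** (drimane numbering: ring A = C1–C5 and C10, ring B = C5–C10, C11 = the OCH2 carbon)
1. Target 17 ⇒ C1=C2 dehydrogenation and Mitsunobu disconnection of the C11–O bond ⇒ hydroxy ketone 14 + isofraxidin 15.
2. 14 ⇒ C3–C4 bond: ring A is closed last, by a hydrogen-atom-transfer-initiated 6-exo radical cyclization of the isopropenyl group on C5 onto the nitrile carbon C3 of the monocyclic ring-B nitrile 12.
3. Enabling feature: in ring A the quaternary C4 carries two methyls next to the C3 carbonyl, so C4 is an isopropenyl carbon plus one hydrogen atom (a tertiary radical) and C3 is a masked nitrile; the C5 isopropenyl and the C10 cyanoethyl are trans on ring B, which fixes the trans ring fusion.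
4. 12 ⇒ [2,3]-Wittig–Still rearrangement (C9–C11 bond, C7=C8) ⇒ Wharton transposition ⇒ epoxidation ⇒ cyano enone 4 ⇒ two α′-alkylations at C10 of (S)-carvone 1, which supplies ring B, C5 and the future C4.
5. Ring order: ring B (from 1), then ring A (step 7); the coumarin rings come with 15.

Key step: step 7

Assumption: isofraxidin 15 and tributyl(iodomethyl)stannane 8 are taken as purchasable, and the minor cis epimer of 2 is carried on because its C6 centre is erased in step 2.

Step 1
Reactants: 1 (S)-(+)-carvone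
Product: 2 (5S,6R)-2,6-dimethyl-5-(prop-1-en-2-yl)cyclohex-2-en-1-one
Conditions: LiN(iPr)2 (1.1 equiv), THF, −78 °C; MeI, −78 → 0 °C
Reagents that add atoms: iodomethane, CI
Why: Kinetic α′-deprotonation gives the cross-conjugated lithium dienolate, which is C-methylated (enolate alkylation) mainly trans to the isopropenyl group; this centre is planarized again in step 2, so its configuration does not matter.

Step 2
Reactants: 2 (5S,6R)-2,6-dimethyl-5-(prop-1-en-2-yl)cyclohex-2-en-1-one; 3 acrylonitrile
Product: 4 3-[(1R,6R)-1,3-dimethyl-2-oxo-6-(prop-1-en-2-yl)cyclohex-3-en-1-yl]propanenitrile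
Conditions: LiN(iPr)2 (1.05 equiv), THF, −78 °C; 3 (1.2 equiv), −78 → −40 °C; AcOH
Reagents that add atoms: none
Why: Michael addition of the tetrasubstituted kinetic enolate to acrylonitrile should set the quaternary C10, the acceptor approaching the enolate face anti to the neighbouring C5 isopropenyl group so that the cyanoethyl chain ends trans and the methyl cis to it.

Step 3
Reactants: 4 3-[(1R,6R)-1,3-dimethyl-2-oxo-6-(prop-1-en-2-yl)cyclohex-3-en-1-yl]propanenitrile
Product: 5 3-[(1S,3R,4R,6S)-1,3-dimethyl-2-oxo-4-(prop-1-en-2-yl)-7-oxabicyclo[4.1.0]heptan-3-yl]propanenitrile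
Conditions: t-BuOOH (2 equiv, in decane), DBU (1.5 equiv), CH2Cl2, 0 °C → rt
Reagents that add atoms: tert-butyl hydroperoxide, CC(C)(C)OO
Why: Weitz–Scheffer nucleophilic epoxidation touches only the enone; the peroxide anion should add axially to C7 anti to the C5 isopropenyl group, as with carvone itself, giving the epoxide trans to isopropenyl, while the nitrile and the isolated alkene are inert to t-BuOO−.

Step 4
Reactants: 5 3-[(1S,3R,4R,6S)-1,3-dimethyl-2-oxo-4-(prop-1-en-2-yl)-7-oxabicyclo[4.1.0]heptan-3-yl]propanenitrile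
Product: 7 3-[(1S,4S,6R)-4-hydroxy-1,3-dimethyl-6-(prop-1-en-2-yl)cyclohex-2-en-1-yl]propanenitrile, via epoxy hydrazone 6 (not isolated)
Conditions: N2H4·H2O (3 equiv), AcOH (0.5 equiv), MeOH, 0 °C → rt
Reagents that add atoms: none
Why: Wharton reaction: the epoxy hydrazone opens to a vinyl diazene that loses N2, moving the oxygen function to C7 and the alkene to C8=C9; the C7–O bond of the epoxide is never broken, so the C7 carbinol keeps the epoxide configuration (OH trans to isopropenyl).

Step 5
Reactants: 7 3-[(1S,4S,6R)-4-hydroxy-1,3-dimethyl-6-(prop-1-en-2-yl)cyclohex-2-en-1-yl]propanenitrile; 8 tributyl(iodomethyl)stannane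
Product: 9 3-[(1S,4S,6R)-1,3-dimethyl-6-(prop-1-en-2-yl)-4-[(tributylstannyl)methoxy]cyclohex-2-en-1-yl]propanenitrile
Conditions: KH (1.1 equiv), THF, 0 °C; 8 (1.3 equiv), 18-crown-6 (10 mol %), 0 °C → rt
Reagents that add atoms: none
Why: Williamson etherification of the potassium alkoxide with the reactive iodomethylstannane should be much faster than any reaction at the weakly acidic nitrile α-position, and no stereocentre is touched.

Step 6
Reactants: 9 3-[(1S,4S,6R)-1,3-dimethyl-6-(prop-1-en-2-yl)-4-[(tributylstannyl)methoxy]cyclohex-2-en-1-yl]propanenitrile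
Product: 12 3-[(1R,2S,6R)-2-(hydroxymethyl)-1,3-dimethyl-6-(prop-1-en-2-yl)cyclohex-3-en-1-yl]propanenitrile, via lithiated nitrile 10 (not isolated), via alkoxymethyllithium 11 (not isolated)
Conditions: LiN(iPr)2 (1.05 equiv), THF, −78 °C; n-BuLi (1.2 equiv), −78 → −40 °C; then H2O
Reagents that add atoms: none
Why: [2,3]-Wittig–Still rearrangement: with the nitrile masked in the flask as its N-lithio keteniminate, tin–lithium exchange gives the α-alkoxymethyllithium, whose carbanion is delivered suprafacially from the pseudoaxial C7 oxygen to C9 on the face anti to the isopropenyl and C10-methyl groups, which sets C9 (CH2OH trans to the C10 methyl) and moves the alkene to C7=C8.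

Step 7
Reactants: 12 3-[(1R,2S,6R)-2-(hydroxymethyl)-1,3-dimethyl-6-(prop-1-en-2-yl)cyclohex-3-en-1-yl]propanenitrile
Product: 14 (4aR,5S,8aS)-5-(hydroxymethyl)-1,1,4a,6-tetramethyl-3,4,4a,5,8,8a-hexahydronaphthalen-2(1H)-one, via ketimine 13 (not isolated)
Conditions: Fe(acac)3 (30 mol %), PhSiH3 (2.5 equiv), EtOH, 60 °C; then 1 M HCl, THF, rt
Reagents that add atoms: water, O
Why: An iron hydride formed from Fe(acac)3, PhSiH3 and EtOH transfers a hydrogen atom to the CH2 terminus of the isopropenyl group, which creates the second C4 methyl and the tertiary C4 radical; this radical adds to the nitrile carbon C3, the iminyl radical is reduced to the N–H ketimine 13, and acidic work-up hydrolyses it to the C3 ketone. The closest known reaction type is the Mukaiyama-type metal-hydride hydrogen-atom-transfer reductive cyclization of alkenyl nitriles to α-quaternary cycloalkanones, with the related alkene–ketone and alkene–aldehyde cyclizations. Ring A is closed in the 6-exo-dig mode through a chair-like transition state spanning C4–C5–C10–C1–C2–C3. No new stereocentre is formed, since C4 carries two methyls; the trans ring fusion follows from the preset trans, diequatorial arrangement of the C5 isopropenyl and C10 cyanoethyl groups on ring B. The step needs chemoselective hydrogen-atom transfer to the 1,1-disubstituted alkene rather than the more hindered trisubstituted C7=C8 alkene, Markovnikov radical formation, and cyclization faster than radical reduction; the substrate secures this because the isopropenyl group is the most accessible electron-rich alkene, every alternative acceptor would require a four-membered or 5-endo closure, and the quaternary C10 pre-organizes the chain.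

Step 8
Reactants: 14 (4aR,5S,8aS)-5-(hydroxymethyl)-1,1,4a,6-tetramethyl-3,4,4a,5,8,8a-hexahydronaphthalen-2(1H)-one; 15 isofraxidin (7-hydroxy-6,8-dimethoxy-2H-chromen-2-one)
Product: 16 6,8-dimethoxy-7-{[(1S,4aS,8aR)-2,5,5,8a-tetramethyl-6-oxo-1,4,4a,5,6,7,8,8a-octahydronaphthalen-1-yl]methoxy}-2H-chromen-2-one
Conditions: PPh3 (1.5 equiv), DIAD (1.5 equiv), THF, 0 → 40 °C
Reagents that add atoms: none
Why: Mitsunobu etherification of the primary C11 alcohol with the acidic 7-hydroxycoumarin should form the aryl ether at a CH2 carbon, so no stereocentre is involved and the ketone and alkene are untouched.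

Step 9
Reactants: 16 6,8-dimethoxy-7-{[(1S,4aS,8aR)-2,5,5,8a-tetramethyl-6-oxo-1,4,4a,5,6,7,8,8a-octahydronaphthalen-1-yl]methoxy}-2H-chromen-2-one
Product: 17 6,8-dimethoxy-7-{[(1S,4aS,8aR)-2,5,5,8a-tetramethyl-6-oxo-1,4,4a,5,6,8a-hexahydronaphthalen-1-yl]methoxy}-2H-chromen-2-one
Conditions: IBX (2.5 equiv), DMSO, 75 °C
Reagents that add atoms: none
Why: IBX dehydrogenation of a ketone to its enone is well established for 4,4-dimethyl-3-keto terpenoids that also contain a trisubstituted alkene; the ketone can enolize only toward C2 because C4 is quaternary, so the C1=C2 bond forms regiospecifically and no stereocentre is affected.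

**Compound list**
1 | (S)-(+)-carvone, (5S)-2-methyl-5-(prop-1-en-2-yl)cyclohex-2-en-1-one | O=C1C(C)=CC[C@H](C(C)=C)C1 | starting material
2 | (5S,6R)-2,6-dimethyl-5-(prop-1-en-2-yl)cyclohex-2-en-1-one (trans-6-methylcarvone) | O=C1C(C)=CC[C@H](C(C)=C)[C@H]1C | intermediate
3 | acrylonitrile | C=CC#N | starting material
4 | 3-[(1R,6R)-1,3-dimethyl-2-oxo-6-(prop-1-en-2-yl)cyclohex-3-en-1-yl]propanenitrile | O=C1C(C)=CC[C@H](C(C)=C)[C@]1(CCC#N)C | intermediate
5 | 3-[(1S,3R,4R,6S)-1,3-dimethyl-2-oxo-4-(prop-1-en-2-yl)-7-oxabicyclo[4.1.0]heptan-3-yl]propanenitrile | O=C1[C@@]2(C)O[C@H]2C[C@H](C(C)=C)[C@]1(CCC#N)C | intermediate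
6 | hydrazone of 5 at the ring carbonyl (epoxy hydrazone) | NN=C1[C@@]2(C)O[C@H]2C[C@H](C(C)=C)[C@]1(CCC#N)C | intermediate
7 | 3-[(1S,4S,6R)-4-hydroxy-1,3-dimethyl-6-(prop-1-en-2-yl)cyclohex-2-en-1-yl]propanenitrile | C[C@]1(CCC#N)C=C(C)[C@@H](O)C[C@@H]1C(C)=C | intermediate
8 | tributyl(iodomethyl)stannane | CCCC[Sn](CCCC)(CCCC)CI | starting material
9 | 3-[(1S,4S,6R)-1,3-dimethyl-6-(prop-1-en-2-yl)-4-[(tributylstannyl)methoxy]cyclohex-2-en-1-yl]propanenitrile | C[C@]1(CCC#N)C=C(C)[C@@H](OC[Sn](CCCC)(CCCC)CCCC)C[C@@H]1C(C)=C | intermediate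
10 | N-lithio keteniminate of 9 (lithiated nitrile) | C[C@]1(CC=C=N[Li])C=C(C)[C@@H](OC[Sn](CCCC)(CCCC)CCCC)C[C@@H]1C(C)=C | intermediate
11 | lithiomethyl ether of 7 bearing the N-lithio keteniminate (alkoxymethyllithium) | C[C@]1(CC=C=N[Li])C=C(C)[C@@H](OC[Li])C[C@@H]1C(C)=C | intermediate
12 | 3-[(1R,2S,6R)-2-(hydroxymethyl)-1,3-dimethyl-6-(prop-1-en-2-yl)cyclohex-3-en-1-yl]propanenitrile | OC[C@H]1C(C)=CC[C@H](C(C)=C)[C@]1(CCC#N)C | intermediate
13 | [(1S,4aS,8aR)-6-imino-2,5,5,8a-tetramethyl-1,4,4a,5,6,7,8,8a-octahydronaphthalen-1-yl]methanol (N–H ketimine) | OC[C@H]1C(C)=CC[C@@H]2C(C)(C)C(=N)CC[C@]21C | intermediate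
14 | (4aR,5S,8aS)-5-(hydroxymethyl)-1,1,4a,6-tetramethyl-3,4,4a,5,8,8a-hexahydronaphthalen-2(1H)-one | OC[C@H]1C(C)=CC[C@@H]2C(C)(C)C(=O)CC[C@]21C | intermediate
15 | isofraxidin, 7-hydroxy-6,8-dimethoxy-2H-chromen-2-one | COc1cc2ccc(=O)oc2c(OC)c1O | starting material
16 | 6,8-dimethoxy-7-{[(1S,4aS,8aR)-2,5,5,8a-tetramethyl-6-oxo-1,4,4a,5,6,7,8,8a-octahydronaphthalen-1-yl]methoxy}-2H-chromen-2-one | COc1cc2ccc(=O)oc2c(OC)c1OC[C@H]1C(C)=CC[C@@H]2C(C)(C)C(=O)CC[C@]21C | intermediate
17 | 6,8-dimethoxy-7-{[(1S,4aS,8aR)-2,5,5,8a-tetramethyl-6-oxo-1,4,4a,5,6,8a-hexahydronaphthalen-1-yl]methoxy}-2H-chromen-2-one | COc1cc2ccc(=O)oc2c(OC)c1OC[C@H]1C(C)=CC[C@@H]2C(C)(C)C(=O)C=C[C@]21C | target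

Total step count: 9. Longest linear sequence: 9 steps, from 1 to 17.

**Steps most likely to fail**

Step 4. Condensation of hydrazine at the C9 carbonyl, which is flanked by the quaternary C10 and the fully substituted epoxide carbon C8, may be too slow, so that hydrazine opens the epoxide instead or the epoxy ketone is simply recovered. The fallback sets out from 5 and avoids carbonyl condensation. NaBH4 in MeOH at 0 °C should reduce the ketone to the epoxy alcohol 3-[2-hydroxy-1,3-dimethyl-4-(prop-1-en-2-yl)-7-oxabicyclo[4.1.0]heptan-3-yl]propanenitrile F3 (either carbinol epimer serves). 1,1′-Thiocarbonyldiimidazole and DMAP in toluene at 80 °C should give the thiocarbonyl derivative O-[3-(2-cyanoethyl)-1,3-dimethyl-4-(prop-1-en-2-yl)-7-oxabicyclo[4.1.0]heptan-2-yl] 1H-imidazole-1-carbothioate F4. Bu3SnH and AIBN in benzene at 80 °C would then generate the C9 radical, which opens the adjacent oxirane to the C7 alkoxy radical and, after hydrogen transfer from the stannane, gives the transposed allylic alcohol with unchanged C7 configuration (a radical epoxide fragmentation started in the Barton–McCombie manner). The fallback comes back to the route at 7.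

Step 2. Anionic oligomerization of acrylonitrile and proton transfer between the adduct anion and unreacted ketone may outrun clean one-to-one conjugate addition of the hindered tetrasubstituted enolate. The fallback sets out from 2 and replaces the Michael addition by an alkylation. LiN(iPr)2 in THF at −78 °C followed by allyl bromide should give, with the same facial preference, the allyl ketone (5R,6R)-2,6-dimethyl-6-(prop-2-en-1-yl)-5-(prop-1-en-2-yl)cyclohex-2-en-1-one F1. An aldehyde-selective Wacker oxidation of the monosubstituted alkene (PdCl2(PhCN)2, CuCl2, AgNO2, O2, t-BuOH/MeNO2) should give the aldehyde 3-[(1R,6R)-1,3-dimethyl-2-oxo-6-(prop-1-en-2-yl)cyclohex-3-en-1-yl]propanal F2. Hydroxylamine-O-sulfonic acid in H2O/THF would convert the aldehyde into the nitrile. The fallback comes back to the route at 4.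

Step 7. Addition of the tertiary radical to the nitrile may be slower than its premature reduction to the isopropyl compound, and hydrogen-atom transfer may also reach the C7=C8 alkene. The fallback sets out from 12 and uses a much faster radical acceptor with a different endgame. i-Bu2AlH in CH2Cl2 at −78 °C, followed by aqueous tartaric acid work-up, should give the hydroxy aldehyde 3-[(1R,2S,6R)-2-(hydroxymethyl)-1,3-dimethyl-6-(prop-1-en-2-yl)cyclohex-3-en-1-yl]propanal F5. The known Fe(acac)3/PhSiH3/EtOH reductive alkene–aldehyde radical cyclization should close ring A at the same C3–C4 bond and give the diol (4aR,5S,8aS)-5-(hydroxymethyl)-1,1,4a,6-tetramethyl-1,2,3,4,4a,5,8,8a-octahydronaphthalen-2-ol F6 as a mixture of C3 carbinol epimers. A Mitsunobu reaction with 15, selective for the primary C11 hydroxyl over the hindered secondary one, should give the ether alcohol 7-{[(1S,4aS,8aR)-6-hydroxy-2,5,5,8a-tetramethyl-1,4,4a,5,6,7,8,8a-octahydronaphthalen-1-yl]methoxy}-6,8-dimethoxy-2H-chromen-2-one F7. An excess of IBX in DMSO at 80 °C would then oxidize the C3 carbinol and dehydrogenate the ketone in the same flask. The fallback comes back to the route at 17.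

**Further compounds**
F1 | step 2 | (5R,6R)-2,6-dimethyl-6-(prop-2-en-1-yl)-5-(prop-1-en-2-yl)cyclohex-2-en-1-one | O=C1C(C)=CC[C@H](C(C)=C)[C@]1(CC=C)C
F2 | step 2 | 3-[(1R,6R)-1,3-dimethyl-2-oxo-6-(prop-1-en-2-yl)cyclohex-3-en-1-yl]propanal | O=C1C(C)=CC[C@H](C(C)=C)[C@]1(CCC=O)C
F3 | step 4 | 3-[2-hydroxy-1,3-dimethyl-4-(prop-1-en-2-yl)-7-oxabicyclo[4.1.0]heptan-3-yl]propanenitrile (carbinol epimers, other centres as in 5) | OC1[C@@]2(C)O[C@H]2C[C@H](C(C)=C)[C@]1(CCC#N)C
F4 | step 4 | O-[3-(2-cyanoethyl)-1,3-dimethyl-4-(prop-1-en-2-yl)-7-oxabicyclo[4.1.0]heptan-2-yl] 1H-imidazole-1-carbothioate | S=C(OC1[C@@]2(C)O[C@H]2C[C@H](C(C)=C)[C@]1(CCC#N)C)n1ccnc1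
F5 | step 7 | 3-[(1R,2S,6R)-2-(hydroxymethyl)-1,3-dimethyl-6-(prop-1-en-2-yl)cyclohex-3-en-1-yl]propanal | OC[C@H]1C(C)=CC[C@H](C(C)=C)[C@]1(CCC=O)C
F6 | step 7 | (4aR,5S,8aS)-5-(hydroxymethyl)-1,1,4a,6-tetramethyl-1,2,3,4,4a,5,8,8a-octahydronaphthalen-2-ol (carbinol epimers) | OC[C@H]1C(C)=CC[C@@H]2C(C)(C)C(O)CC[C@]21C
F7 | step 7 | 7-{[(1S,4aS,8aR)-6-hydroxy-2,5,5,8a-tetramethyl-1,4,4a,5,6,7,8,8a-octahydronaphthalen-1-yl]methoxy}-6,8-dimethoxy-2H-chromen-2-one | COc1cc2ccc(=O)oc2c(OC)c1OC[C@H]1C(C)=CC[C@@H]2C(C)(C)C(O)CC[C@]21C
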